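The plan reconnects C1 to C5, which turns the ten-membered carbocycle into a cis-fused hydroazulene. In the target, the C1 ketone, the Z C4=C5 alkene and the C15 hydroxyl are spaced as the donor, breaking bond and leaving group of a Grob fragmentation. The precursor is a tertiary C1 carbinol in a 5-7 bicycle with a C3 ketone and a C4–C15 spiro-epoxide whose oxygen is trans to H5. One operation on it merges both small rings into the ten-membered ring and reveals the ketone, alkene and CH2OH together. The bicycle comes from (R)-citramalic acid by allylboration, ring-closing metathesis, iodolactonisation and a 5-exo-dig radical cyclisation. Acid then closes the C3–O–C10 furanone.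

Key step: step 22

Remarks
- **Numbering (used for every compound).** C1 is the ketone. C2 and C3 are the furanone carbons. C4 bears C15. C5 is the alkene CH and C6 the lactone OCH. C7 bears C11, with C12 the carbonyl and C13 the methylene. C8 is the isovalerate CH, C9 the CH2, and C10 bears C14 and the ether oxygen. Ring A is C1–C5 and ring B is C1, C5–C10.
- **Faces.** Ring B is drawn with C1, C5, C6, C7, C8, C9, C10 running clockwise. β points to the viewer and α points away. The target is 6α-O, 7α-C11, 8α-O, 10β-O, 10α-CH3, which corresponds to 6S,7R,8R,10R.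
- **Stereochemistry of the given structure.** Its lactone is cis-fused and cis to the C8 ester. The route is planned for exactly this all-cis C6/C7/C8 array.
- **C1 and C5.** These centres of the bicycle vanish in step 22. Only the trans relation between H5 and the epoxide oxygen matters.
- **Geometry in the cis-fused bicycle.** O1 (α) and the epoxide oxygen (β) lie on opposite faces of ring A, so one metal centre cannot hold both. More than two equivalents of Ti(OiPr)4 are therefore planned. In a five-membered ring the anti alignment is only approximate.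
- **Protection of O10.** O10 is carried as a methoxymethyl acetal. A silyl group next to the C1 alkoxide could shift onto it, and the acetal also permits chelation in step 11.
- **Closure of ring A.** An aldol closure was not used. It would be a 5-(enolendo)-exo-trig process. It would also pass through a 2-methylene-1,4-diketone whose acidic H5 is flanked by a β-acyloxy group.

Step 1
Reactants: 1 (R)-citramalic acid
Product: 2 dioxolanone acid [(4R)-2,2,4-trimethyl-5-oxo-1,3-dioxolan-4-yl]acetic acid
Conditions: Me2C(OMe)2, TsOH·H2O (cat.), acetone, rt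
Reagents that add atoms: 2,2-dimethoxypropane COC(C)(C)OC
Why: Acid-catalysed acetal exchange (1,3-dioxolan-4-one formation) ties the tertiary hydroxyl and the adjacent C1 carboxyl into a five-membered ring in preference to the six-membered alternative, which leaves only the C8 carboxyl free and keeps the chiral-pool C10 centre untouched.

Step 2
Reactants: 2 dioxolanone acid
Product: 3 S-ethyl thioester of 2
Conditions: EtSH, DCC, DMAP (cat.), CH2Cl2, 0 °C to rt
Reagents that add atoms: ethanethiol CCS
Why: Carbodiimide (Steglich-type) thioesterification activates the only free carboxyl under neutral conditions that the dioxolanone tolerates.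

Step 3
Reactants: 3 S-ethyl thioester
Product: 4 C8 aldehyde [(4R)-2,2,4-trimethyl-5-oxo-1,3-dioxolan-4-yl]acetaldehyde
Conditions: Et3SiH, 10% Pd/C, acetone, rt
Reagents that add atoms: none
Why: The Fukuyama reduction stops at the aldehyde and is neutral, so the β-oxygenated aldehyde cannot eliminate and the dioxolanone is not reduced.

Step 4
Reactants: 5 allylboronic acid pinacol ester; 6 tert-butyl but-3-enoate (excess)
Product: 7 tert-butyl (E)-5-(4,4,5,5-tetramethyl-1,3,2-dioxaborolan-2-yl)pent-3-enoate
Conditions: second-generation Hoveyda–Grubbs catalyst (2 mol%), CH2Cl2, 40 °C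
Reagents that add atoms: none
Why: Olefin cross-metathesis of two unhindered terminal alkenes should favour the thermodynamically preferred E allylboronate, and the excess of 6 limits homodimerisation of 5.

Step 5
Reactants: 4 C8 aldehyde; 7 (E)-allylboronate
Product: 8 anti homoallylic alcohol tert-butyl (3S,4R)-3-ethenyl-4-hydroxy-5-[(4R)-2,2,4-trimethyl-5-oxo-1,3-dioxolan-4-yl]pentanoate
Conditions: (S)-TRIP [(S)-3,3'-bis(2,4,6-triisopropylphenyl)-1,1'-binaphthyl-2,2'-diyl hydrogen phosphate] (5 mol%), 4 Å MS, toluene, −30 °C
Reagents that add atoms: none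
Why: Chiral phosphoric acid catalysed allylboration runs through a closed chair transition state, so the E geometry of 7 becomes the anti C7/C8 relationship and the catalyst antipode is chosen for Si-face attack on the aldehyde, which sets C8 (R) and C7 independently of the remote C10 centre.

Step 6
Reactants: 8 anti homoallylic alcohol
Product: 9 C8 triethylsilyl ether of 8
Conditions: Et3SiCl, imidazole, CH2Cl2, 0 °C
Reagents that add atoms: chlorotriethylsilane CC[Si](Cl)(CC)CC
Why: Standard silylation of the only free (secondary) hydroxyl blocks lactonisation and protects O8 from the organometallic reagents that follow.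

Step 7
Reactants: 9 silyl ether
Product: 10 Weinreb amide tert-butyl (3S,4R,6R)-3-ethenyl-6-hydroxy-7-[methoxy(methyl)amino]-6-methyl-7-oxo-4-(triethylsilyloxy)heptanoate
Conditions: MeNH(OMe)·HCl, iPrMgCl, THF, −20 to 0 °C
Reagents that add atoms: N,O-dimethylhydroxylamine hydrochloride CNOC.Cl
Why: Aminolysis of the activated dioxolanone by the chloromagnesium amide (Weinreb amide synthesis) releases acetone and the C10 hydroxyl, while the bulky tert-butyl ester is left alone.

Step 8
Reactants: 10 Weinreb amide
Product: 11 C10 methoxymethyl ether of 10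
Conditions: MeOCH2Cl, iPr2NEt, Bu4NI (cat.), CH2Cl2, 40 °C
Reagents that add atoms: chloromethyl methyl ether COCCl
Why: O-alkylation of the tertiary hydroxyl with the reactive α-chloro ether gives an acetal that chelates in step 11, cannot migrate in step 22 and falls off in the final acid step.

Step 9
Reactants: 11 protected Weinreb amide
Product: 12 vinyl ketone tert-butyl (3S,4R,6R)-3-ethenyl-6-(methoxymethoxy)-6-methyl-7-oxo-4-(triethylsilyloxy)non-8-enoate
Conditions: CH2=CHMgBr, THF, −20 to 0 °C; inverse quench into cold aq. NH4Cl
Reagents that add atoms: vinylmagnesium bromide C=C[Mg]Br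
Why: In the Weinreb ketone synthesis the chelated tetrahedral adduct survives until the quench, so no second addition occurs, and the inverse quench keeps the liberated amine from adding to the enone.

Step 10
Reactants: 12 vinyl ketone
Product: 13 cycloheptenone (C1 ketone; C5=C6; 7α-CH2CO2tBu; 8α-OSiEt3; 10β-OCH2OMe; 10α-CH3)
Conditions: second-generation Grubbs catalyst (5 mol%), CH2Cl2 (2 mM), 40 °C
Reagents that add atoms: none
Why: Ring-closing metathesis of the enone vinyl group onto the C6 vinyl group closes ring B, helped by the quaternary C10 and driven by loss of ethene, without touching a stereocentre.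

Step 11
Reactants: 13 cycloheptenone; 14 (4-bromobut-1-yn-1-yl)trimethylsilane
Product: 16 1α-carbinol bearing the β-oriented 4-(trimethylsilyl)but-3-ynyl chain, via Grignard reagent 15 (not isolated)
Conditions: 14, Mg, THF, rt; then 13, LaCl3·2LiCl, THF, −78 to −40 °C
Reagents that add atoms: none
Why: In this chelation-controlled 1,2-addition of a Grignard reagent to an α-alkoxy enone the metal ties O1 to the C10 acetal oxygen and the α face is screened by C14, the 8-silyloxy group and the C7 side chain, so the C2–C3–C4–C15 chain enters from the β face (a centre erased in step 22), while LaCl3·2LiCl and the branched C7 disfavour 1,4-addition.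

Step 12
Reactants: 16 1α-carbinol
Product: 19 tert-butyl acrylate (C11=C13 installed), via Mannich base 17 (not isolated), via ammonium iodide 18 (not isolated)
Conditions: LiN(iPr)2 (2.3 equiv), THF, −78 °C; Me2N=CH2 I, −78 °C to rt; MeOH quench, then MeI, rt; then sat. aq. NaHCO3, CH2Cl2, rt
Reagents that add atoms: N,N-dimethylmethyleneiminium iodide C=[N+](C)C.[I-]
Why: The ester enolate Mannich reaction with Eschenmoser's salt, quaternisation and Hofmann-type elimination form the standard α-methylenation sequence, placed here because no organometallic reagent follows and no other enolisable carbonyl is present.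

Step 13
Reactants: 19 tert-butyl acrylate
Product: 20 terminal alkyne with free 8α-hydroxyl
Conditions: Bu4NF, AcOH (1:1), THF, 0 °C to rt
Reagents that add atoms: none
Why: Buffered fluoride desilylation removes the alkynyl and the O8 silyl groups in one operation, and the buffer keeps the O8 alkoxide from attacking the ester.

Step 14
Reactants: 20 terminal alkyne
Product: 21 iodolactone (6α-O cis-fused α-methylene lactone; 5β-I; 8α-OH)
Conditions: I2, NaHCO3, MeCN, 0 °C, dark
Reagents that add atoms: iodine II
Why: In this 5-exo iodolactonisation only the β-face iodonium ion can be opened by the carbonyl oxygen of the α-oriented C7 side chain, which sets 6α-O (6R, cis-fused) and 5β-I by anti addition while the tert-butyl group leaves as isobutene, and the acrylate and the alkyne react more slowly with iodine.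

Step 15
Reactants: 21 iodolactone; 22 isovaleryl chloride
Product: 23 8α-isovalerate of 21
Conditions: pyridine, DMAP (cat.), CH2Cl2, 0 °C to rt
Reagents that add atoms: none
Why: Nucleophile-catalysed acylation reaches only the secondary O8 because O1 is tertiary, and the iodide has no anti-periplanar hydrogen for elimination.

Step 16
Reactants: 23 iodo isovalerate
Product: 24 cis-fused hydroazulene (1α-OH; 5α-H; C4=C15 exocyclic methylene)
Conditions: Bu3SnH (slow addition), AIBN (cat.), toluene (5 mM), 85 °C
Reagents that add atoms: none
Why: In this tin hydride mediated 5-exo-dig radical cyclisation the C5 radical adds to the inner alkyne carbon of the β chain on the neighbouring C1, so ring A can only form cis-fused (5α-H), and the vinyl radical takes up hydrogen, with high dilution and slow addition holding back direct reduction and attack on the methylene lactone.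

Step 17
Reactants: 24 hydroazulene
Product: 25 3α-allylic alcohol
Conditions: SeO2 (0.3 equiv), tBuOOH, CH2Cl2, 0 °C to rt
Reagents that add atoms: tert-butyl hydroperoxide CC(C)(C)OO
Why: Selenium dioxide allylic oxidation (ene reaction then [2,3]-shift) touches only the electron-rich C4=C15 alkene, prefers the C3 methylene over the hindered C5 methine as in related guaianolides, and delivers oxygen from the convex α face (a centre reset in step 19).

Step 18
Reactants: 25 3α-allylic alcohol
Product: 26 α-methylene cyclopentanone (C3 ketone; C4=C15)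
Conditions: Dess–Martin periodinane, CH2Cl2, 0 °C to rt
Reagents that add atoms: none
Why: Dess–Martin oxidation converts the only oxidisable carbinol under near-neutral conditions that spare the β-hydroxy ketone unit.

Step 19
Reactants: 26 enone
Product: 27 3β-allylic alcohol
Conditions: NaBH4, CeCl3·7H2O, MeOH, −78 °C
Reagents that add atoms: none
Why: In the Luche reduction hydride adds 1,2 from the convex α face (H5 and O1 there, C6 and C10 on the other face), which places the hydroxyl on the concave β face, and at this temperature the methylene lactone is not reduced.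

Step 20
Reactants: 27 3β-allylic alcohol
Product: 28 epoxy diol (4β-O spiro-epoxide; C15 α; 3β-OH; 1α-OH)
Conditions: VO(acac)2 (5 mol%), tBuOOH, CH2Cl2, 0 °C
Reagents that add atoms: tert-butyl hydroperoxide CC(C)(C)OO
Why: In this hydroxyl-directed vanadium-catalysed epoxidation the allylic 3β-hydroxyl carries the peroxide to the β face of C4=C15 and so sets C4 with its oxygen trans to H5, an allylic director being far more effective than the hindered homoallylic O1, and the electron-poor lactone methylene is inert.

Step 21
Reactants: 28 epoxy diol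
Product: 29 hydroazulene C1 carbinol with C3 ketone and C4 spiro-epoxide
Conditions: Dess–Martin periodinane, CH2Cl2, 0 °C to rt
Reagents that add atoms: none
Why: Dess–Martin oxidation of the single secondary carbinol gives the α,β-epoxy ketone without opening the epoxide or disturbing C4.

Step 22
Reactants: 29 epoxy ketone carbinol
Product: 30 ten-membered C1/C3 diketone with Z C4=C5 alkene and free C15 hydroxyl
Conditions: Ti(OiPr)4 (2.2 equiv), 4 Å MS, CH2Cl2, 0 °C to rt; aq. citric acid work-up
Reagents that add atoms: none
Why: The hindered C1 hydroxyl exchanges onto titanium (helped by the neighbouring C10 acetal oxygen) while a second titanium centre chelates O3 and the epoxide oxygen on the opposite β face, and the alkoxide lone pair then pushes the C1–C5 σ bond into the C4–O σ* orbital, so that the C1 carbonyl, the C4=C5 π bond and the C15 alkoxide arise in one concerted Grob-type event. The closest known reaction type is the Lewis acid or amine promoted epoxy alcohol fragmentation of fused bicycles to medium-ring keto allylic alcohols. No ring is closed by bond formation: rings A and B merge into the ten-membered ring by scission of their shared bond, driven by release of epoxide strain and by conjugation of the new alkene with the C3 carbonyl. No stereocentre is created, and the alkene geometry is stereospecific, because with the epoxide oxygen trans to H5 (cis to C6) an envelope pucker of ring A brings C4–O to roughly 160° from C1–C5 and C3 must then end up cis to C6 (Z). The step needs C1–C5 cleavage to win over C1–C2 cleavage and over loss of water: retro-aldol opening is the reverse of a 5-(enolendo)-exo-trig closure, its breaking bond lies near the nodal plane of the C3 carbonyl and it can simply re-close, while the Grob pathway has no way back and ends in a weakly basic titanium β-diketonate. The acetal on O10 cannot move to O1, and the mild medium should leave the methylene lactone and the isovalerate untouched at room temperature.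

Step 23
Reactants: 30 ten-membered diketone
Product: 32 target CNP0171896.2, via hydroxy diketone 31 (not isolated)
Conditions: CF3CO2H, CH2Cl2, H2O (trace), 0 °C to rt
Reagents that add atoms: none
Why: Acid hydrolysis of the acetal frees O10, which adds 5-exo-trig to the C3 carbonyl and loses water (acid-catalysed cyclodehydration of an α'-hydroxy 1,3-diketone to a 3(2H)-furanone), the five-membered closure outrunning the six-membered alternative from O15 onto C1, the vinylogous ester being the thermodynamic sink and no stereocentre being touched.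

Compound list
1 | (R)-citramalic acid | OC(=O)[C@@](C)(CC(=O)O)O | starting material
2 | [(4R)-2,2,4-trimethyl-5-oxo-1,3-dioxolan-4-yl]acetic acid | CC1(C)OC(=O)[C@@](C)(CC(=O)O)O1 | intermediate
3 | S-ethyl [(4R)-2,2,4-trimethyl-5-oxo-1,3-dioxolan-4-yl]ethanethioate | CC1(C)OC(=O)[C@@](C)(CC(=O)SCC)O1 | intermediate
4 | [(4R)-2,2,4-trimethyl-5-oxo-1,3-dioxolan-4-yl]acetaldehyde | CC1(C)OC(=O)[C@@](C)(CC=O)O1 | intermediate
5 | allylboronic acid pinacol ester | C=CCB1OC(C)(C)C(C)(C)O1 | starting material
6 | tert-butyl but-3-enoate | C=CCC(=O)OC(C)(C)C | starting material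
7 | tert-butyl (E)-5-(4,4,5,5-tetramethyl-1,3,2-dioxaborolan-2-yl)pent-3-enoate | CC(C)(C)OC(=O)C/C=C/CB1OC(C)(C)C(C)(C)O1 | intermediate
8 | tert-butyl (3S,4R)-3-ethenyl-4-hydroxy-5-[(4R)-2,2,4-trimethyl-5-oxo-1,3-dioxolan-4-yl]pentanoate | CC1(C)OC(=O)[C@@](C)(C[C@@H](O)[C@@H](CC(=O)OC(C)(C)C)C=C)O1 | intermediate
9 | C8 triethylsilyl ether of 8 | CC1(C)OC(=O)[C@@](C)(C[C@@H](O[Si](CC)(CC)CC)[C@@H](CC(=O)OC(C)(C)C)C=C)O1 | intermediate
10 | Weinreb amide with free C10 hydroxyl (3S,4R,6R) | CON(C)C(=O)[C@@](C)(C[C@@H](O[Si](CC)(CC)CC)[C@@H](CC(=O)OC(C)(C)C)C=C)O | intermediate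
11 | C10 methoxymethyl ether of 10 | CON(C)C(=O)[C@@](C)(C[C@@H](O[Si](CC)(CC)CC)[C@@H](CC(=O)OC(C)(C)C)C=C)OCOC | intermediate
12 | vinyl ketone (3S,4R,6R) | C=CC(=O)[C@@](C)(C[C@@H](O[Si](CC)(CC)CC)[C@@H](CC(=O)OC(C)(C)C)C=C)OCOC | intermediate
13 | cycloheptenone (7α side chain; 8α-OSiEt3; 10β-OCH2OMe) | O=C1C=C[C@H](CC(=O)OC(C)(C)C)[C@H](O[Si](CC)(CC)CC)C[C@@]1(C)OCOC | intermediate
14 | (4-bromobut-1-yn-1-yl)trimethylsilane | C[Si](C)(C)C#CCCBr | starting material
15 | [4-(trimethylsilyl)but-3-yn-1-yl]magnesium bromide | C[Si](C)(C)C#CCC[Mg]Br | intermediate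
16 | 1α-carbinol with β butynyl chain | O[C@]1(CCC#C[Si](C)(C)C)C=C[C@H](CC(=O)OC(C)(C)C)[C@H](O[Si](CC)(CC)CC)C[C@@]1(C)OCOC | intermediate
17 | Mannich base (C11 epimers) | O[C@]1(CCC#C[Si](C)(C)C)C=C[C@H](C(CN(C)C)C(=O)OC(C)(C)C)[C@H](O[Si](CC)(CC)CC)C[C@@]1(C)OCOC | intermediate
18 | trimethylammonium iodide of 17 | O[C@]1(CCC#C[Si](C)(C)C)C=C[C@H](C(C[N+](C)(C)C)C(=O)OC(C)(C)C)[C@H](O[Si](CC)(CC)CC)C[C@@]1(C)OCOC.[I-] | intermediate
19 | tert-butyl acrylate (C11=C13) | O[C@]1(CCC#C[Si](C)(C)C)C=C[C@H](C(=C)C(=O)OC(C)(C)C)[C@H](O[Si](CC)(CC)CC)C[C@@]1(C)OCOC | intermediate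
20 | terminal alkyne with free 8α-OH | O[C@]1(CCC#C)C=C[C@H](C(=C)C(=O)OC(C)(C)C)[C@H](O)C[C@@]1(C)OCOC | intermediate
21 | iodolactone (6α-O; 5β-I; 8α-OH) | C=C1C(=O)O[C@H]2[C@H](I)[C@](O)(CCC#C)[C@@](C)(C[C@@H](O)[C@@H]12)OCOC | intermediate
22 | isovaleryl chloride | CC(C)CC(=O)Cl | starting material
23 | 8α-isovalerate of 21 | C=C1C(=O)O[C@H]2[C@H](I)[C@](O)(CCC#C)[C@@](C)(C[C@@H](OC(=O)CC(C)C)[C@@H]12)OCOC | intermediate
24 | cis-hydroazulene with C4=C15 methylene (1α-OH; 5α-H) | C=C1C(=O)O[C@H]2[C@@H]3C(=C)CC[C@]3(O)[C@@](C)(C[C@@H](OC(=O)CC(C)C)[C@@H]12)OCOC | intermediate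
25 | 3α-allylic alcohol | C=C1C(=O)O[C@H]2[C@@H]3C(=C)[C@@H](O)C[C@]3(O)[C@@](C)(C[C@@H](OC(=O)CC(C)C)[C@@H]12)OCOC | intermediate
26 | C3 enone | C=C1C(=O)O[C@H]2[C@@H]3C(=C)C(=O)C[C@]3(O)[C@@](C)(C[C@@H](OC(=O)CC(C)C)[C@@H]12)OCOC | intermediate
27 | 3β-allylic alcohol | C=C1C(=O)O[C@H]2[C@@H]3C(=C)[C@H](O)C[C@]3(O)[C@@](C)(C[C@@H](OC(=O)CC(C)C)[C@@H]12)OCOC | intermediate
28 | epoxy diol (4β-O; 3β-OH) | C=C1C(=O)O[C@H]2[C@@H]3[C@@]4(CO4)[C@H](O)C[C@]3(O)[C@@](C)(C[C@@H](OC(=O)CC(C)C)[C@@H]12)OCOC | intermediate
29 | hydroazulene C1 carbinol with C3 ketone and C4 spiro-epoxide | C=C1C(=O)O[C@H]2[C@@H]3[C@@]4(CO4)C(=O)C[C@]3(O)[C@@](C)(C[C@@H](OC(=O)CC(C)C)[C@@H]12)OCOC | intermediate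
30 | ten-membered C1/C3 diketone, Z alkene, free C15 hydroxyl, O10 acetal | C=C1C(=O)O[C@H]2/C=C(/CO)C(=O)CC(=O)[C@@](C)(C[C@@H](OC(=O)CC(C)C)[C@@H]12)OCOC | intermediate
31 | C10-hydroxy diketone | C=C1C(=O)O[C@H]2/C=C(/CO)C(=O)CC(=O)[C@@](C)(C[C@@H](OC(=O)CC(C)C)[C@@H]12)O | intermediate
32 | CNP0171896.2 (6S,7R,8R,10R; 4Z) | C=C1C(=O)O[C@H]2/C=C(/CO)C3=CC(=O)[C@@](C)(C[C@@H](OC(=O)CC(C)C)[C@@H]12)O3 | target

Total step count: 23. Longest linear sequence: 22 steps, from 1 through steps 1–3 and 5–23. Step 4 is a one-step branch.

Steps most likely to fail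

**Step 22.**
- *What may go wrong:* Loss of water from the C1 carbinol towards C2 could compete. Transient C1–C2 opening followed by irreversible β-elimination at C5 is a second risk. Slow exchange of the hindered hydroxyl onto titanium could leave time for transesterification by isopropoxide.
- *Fallback:* It sets out from 28 and comes back at 32, and it makes the same C1–C5 cut one oxidation level lower. Without a C3 carbonyl, neither retro-aldol opening nor dehydration is possible. The 3β-alkoxide and the epoxide oxygen can also share one titanium centre. Ti(OiPr)4 in CH2Cl2 should convert 28 into the ten-membered keto diol F1. Et3SiCl and imidazole silylate the primary O15 selectively to give the C15 silyl ether F2. Dess–Martin oxidation of the remaining C3 carbinol gives the silyl-protected diketone F3. CF3CO2H then removes both protecting groups and closes the furanone to 32.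

**Step 14.**
- *What may go wrong:* The tert-butyl ester may be too weak a nucleophile. Iodine would then be consumed by the alkyne or by ether formation from the free hydroxyls.
- *Fallback:* It sets out from 20 and comes back at 21, and it uses a free carboxylate instead. NaH in THF lets the O8 alkoxide displace tert-butoxide to give the 8,12-lactone F4. LiOH in aqueous THF opens this lactone to the hydroxy acrylic acid F5. F5 is not acidified. It is treated directly as its carboxylate with I2 and NaHCO3 in a classical iodolactonisation to 21.

**Step 20.**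
- *What may go wrong:* The C1 hydroxyl may compete as a director, or simple steric approach may take over. Either would put the oxygen on the convex face and lead to the wrong alkene geometry in step 22.
- *Fallback:* It sets out from 27 and comes back at 28, and it replaces metal direction by a covalent tether. Boc2O and DMAP acylate only the secondary O3 to give the 3β-tert-butyl carbonate F6. IBr in toluene at low temperature triggers a 5-exo iodocarbonate cyclisation. This can place the new C4–O bond only cis to O3, and it gives the cyclic iodocarbonate F7. Brief treatment with K2CO3 in MeOH at low temperature opens the carbonate, and the C4 alkoxide displaces iodide at C15 to give 28.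

Further compounds
F1 | step 22 | ten-membered C1 ketone with 3-OH, Z alkene and free C15 hydroxyl | C=C1C(=O)O[C@H]2/C=C(/CO)[C@H](O)CC(=O)[C@@](C)(C[C@@H](OC(=O)CC(C)C)[C@@H]12)OCOC
F2 | step 22 | C15 triethylsilyl ether of F1 | C=C1C(=O)O[C@H]2/C=C(/CO[Si](CC)(CC)CC)[C@H](O)CC(=O)[C@@](C)(C[C@@H](OC(=O)CC(C)C)[C@@H]12)OCOC
F3 | step 22 | C1/C3 diketone with C15 triethylsilyl ether | C=C1C(=O)O[C@H]2/C=C(/CO[Si](CC)(CC)CC)C(=O)CC(=O)[C@@](C)(C[C@@H](OC(=O)CC(C)C)[C@@H]12)OCOC
F4 | step 14 | 8,12-lactone (α-methylene, cis-fused at C7/C8) | C=C1C(=O)O[C@@H]2C[C@@](C)(OCOC)[C@@](O)(CCC#C)C=C[C@H]12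
F5 | step 14 | hydroxy acrylic acid | O[C@]1(CCC#C)C=C[C@H](C(=C)C(=O)O)[C@H](O)C[C@@]1(C)OCOC
F6 | step 20 | 3β-tert-butyl carbonate of 27 | C=C1C(=O)O[C@H]2[C@@H]3C(=C)[C@H](OC(=O)OC(C)(C)C)C[C@]3(O)[C@@](C)(C[C@@H](OC(=O)CC(C)C)[C@@H]12)OCOC
F7 | step 20 | cyclic 3β,4β-carbonate with C15 iodide | C=C1C(=O)O[C@H]2[C@@H]3[C@]4(CI)OC(=O)O[C@@H]4C[C@]3(O)[C@@](C)(C[C@@H](OC(=O)CC(C)C)[C@@H]12)OCOC
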